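Remark on the chemistry: all starting materials are taken as purchased, (1Z)-1-bromoprop-1-ene as the pure Z isomer. Bicyclic compounds are numbered as 2H-cyclohepta[b]furans (O1, C2, C3, C3a, C4 to C8, C8a); ring A is the seven-membered carbocycle, ring B the lactone. The SMILES strings define the configurations.

**Retrosynthetic overview**
- Target ⇐ its C5 silyl ether ⇐ C7 aldehyde: the (Z)-butenoyl group comes from a chromium-mediated addition of (1Z)-1-bromoprop-1-ene and oxidation.
- C7 aldehyde ⇐ C7=C8 alkene of a bicyclic allylic alcohol: reagent-controlled epoxidation on the face of the lactone oxygen, then inverting opening at C8 by 3-methylbutanoic acid (sets C7 and C8, installs the ester).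
- Bicyclic allylic alcohol ⇐ (cyclohepta-1,3-dien-1-yl)methanol + 2-bromoprop-2-enoic acid by a palladium-catalysed formal [3+2] heteroannulation (C3–C3a and O1–C8a in one operation). The enabling feature is that the lactone carbons C3a/C8a adjoin the oxygenated pair C8/C7, so the run C3a–C8a–C8–C7 of ring A is a latent 1,3-diene; annulation at C3a/C8a leaves the C7=C8 alkene exactly where the trans-diol monoester is needed.
- Dienylmethanol ⇐ cyclohept-2-enone (dienyl triflate, Stille hydroxymethylation) ⇐ ring-closing metathesis of a dienone ⇐ Evans syn-aldol (sets C5 and C6).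
- Ring order: ring A first (metathesis), ring B second (key step).

Key step: step 8

**Route**

Step 1
Reactants: 1 (4S)-4-benzyl-3-propanoyl-1,3-oxazolidin-2-one; 2 pent-4-enal
Product: 3 (4S)-4-benzyl-3-[(2S,3R)-3-hydroxy-2-methylhept-6-enoyl]-1,3-oxazolidin-2-one
Conditions: Bu2BOTf, i-Pr2NEt, CH2Cl2, −78 to 0 °C; then pH 7 buffer, MeOH, 30% H2O2, 0 °C
Reagents that add atoms: none
Why: Evans boron-mediated syn-aldol reaction, in which the Z enolate geometry and the benzyl-shielded chair transition state should set C2 (S) and C3 (R) together.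

Step 2
Reactants: 3
Product: 4 (2S,3R)-3-hydroxy-N-methoxy-N,2-dimethylhept-6-enamide
Conditions: MeNH(OMe)·HCl, AlMe3, CH2Cl2, −15 to 0 °C
Reagents that add atoms: N,O-dimethylhydroxylamine hydrochloride, CNOC.Cl
Why: Weinreb transamidation by the aluminium amide, where the free β-hydroxyl directs attack to the exocyclic imide carbonyl and the auxiliary is released without epimerisation at C2.

Step 3
Reactants: 4
Product: 5 (2S,3R)-3-[(tert-butyldimethylsilyl)oxy]-N-methoxy-N,2-dimethylhept-6-enamide
Conditions: TBSOTf, 2,6-lutidine, CH2Cl2, 0 °C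
Reagents that add atoms: tert-butyldimethylsilyl trifluoromethanesulfonate, CC(C)(C)[Si](C)(C)OS(=O)(=O)C(F)(F)F
Why: Silylation of the secondary alcohol by the silyl triflate gives an ether that should survive every step up to the final fluoride treatment.

Step 4
Reactants: 5; 6 vinylmagnesium bromide
Product: 7 (4S,5R)-5-[(tert-butyldimethylsilyl)oxy]-4-methylnona-1,8-dien-3-one
Conditions: THF, 0 °C; inverse quench into cold 1 M HCl
Reagents that add atoms: none
Why: Weinreb ketone synthesis, in which magnesium chelation by the N-methoxy group stops the addition at the ketone stage and the acidic quench keeps the liberated amine from adding to the new enone.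

Step 5
Reactants: 7
Product: 8 (6R,7S)-6-[(tert-butyldimethylsilyl)oxy]-7-methylcyclohept-2-en-1-one
Conditions: second-generation Grubbs catalyst RuCl2(=CHPh)(PCy3)(H2IMes) (5 mol %), CH2Cl2 (5 mM), 40 °C
Reagents that add atoms: none
Why: Ring-closing metathesis of the two terminal alkenes closes ring A as a seven-membered enone with loss of ethene and without touching the stereocentres.

Step 6
Reactants: 8
Product: 9 (6R,7S)-6-[(tert-butyldimethylsilyl)oxy]-7-methylcyclohepta-1,3-dien-1-yl trifluoromethanesulfonate
Conditions: Tf2O, 2,6-di-tert-butyl-4-methylpyridine, CH2Cl2, 0 °C to rt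
Reagents that add atoms: trifluoromethanesulfonic anhydride, O=S(=O)(OS(=O)(=O)C(F)(F)F)C(F)(F)F
Why: Thermodynamic enol triflation of an enone (O-triflation, then loss of a γ-proton) should give the linear conjugated dienyl triflate, as with steroidal 4-en-3-ones, and leave the C7 methine intact.

Step 7
Reactants: 9; 10 (tributylstannyl)methanol
Product: 11 [(6R,7R)-6-[(tert-butyldimethylsilyl)oxy]-7-methylcyclohepta-1,3-dien-1-yl]methanol
Conditions: Pd(PPh3)4 (5 mol %), LiCl (3 equiv), THF, 65 °C
Reagents that add atoms: none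
Why: Stille cross-coupling of an alkenyl triflate with the hydroxymethylstannane replaces the triflate by CH2OH with retention of the diene.

Step 8
Reactants: 11; 12 2-bromoprop-2-enoic acid
Product: 14 (3aS,5R,6R,8aS)-5-[(tert-butyldimethylsilyl)oxy]-7-(hydroxymethyl)-6-methyl-3-methylidene-3,3a,4,5,6,8a-hexahydro-2H-cyclohepta[b]furan-2-one, via allylpalladium carboxylate 13 (not isolated)
Conditions: Pd(OAc)2 (10 mol %), n-Bu4NCl (1 equiv), K2CO3 (2.5 equiv), DMF, 60 °C, slow addition of 12
Reagents that add atoms: none
Why: Proposed new method: zerovalent palladium inserts into the C–Br bond of the 2-bromoacrylate, the 1-carboxyvinylpalladium adds syn across C3=C4 of the diene with the new C–C bond at the unsubstituted terminus C4, and the allylpalladium 13 is closed by its own κO-bound carboxylate at the near allyl terminus (C–O reductive elimination), which gives the lactone and returns zerovalent palladium. The closest known reaction type is the Larock heteroannulation of 1,3-dienes by aryl or alkenyl halides that carry an OH, NHR or CO2H group; the extension is an α-haloacrylic acid as the halide partner, which delivers the complete α-methylene-γ-butyrolactone (two bonds, ring B, two stereocentres, the exocyclic alkene) in one operation. Ring B closes in a 5-exo mode at the allyl terminus, since closure at the far terminus C1 would need a seven-membered ring and a quaternary C–O bond. C3a is set by the face of carbopalladation, expected anti to the C6 silyloxy group (A(1,2) strain with the C1 substituent holds the C7 methyl pseudoaxial on one face, which puts the trans silyloxy group pseudoaxial over C4 on the other), and C8a follows from C3a because palladium, vinyl carbon and carboxylate oxygen stay on one face, so only the cis-fused lactone can form. The step needs carbopalladation at C4 and C–O closure faster than β-hydride elimination: the first is secured by the fully substituted C1, the second by the chelating carboxylate next to the metal, and the free hydroxymethyl group cannot close on the allyl unit because it is trans to C3 on the C1=C2 bond.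

Step 9
Reactants: 14
Product: 15 (3aS,5R,6S,7R,8R,8aR)-5-[(tert-butyldimethylsilyl)oxy]-7,8-epoxy-7-(hydroxymethyl)-6-methyl-3-methylideneoctahydro-2H-cyclohepta[b]furan-2-one (epoxide on the face of the lactone oxygen)
Conditions: Ti(OiPr)4 (20 mol %), D-(−)-diisopropyl tartrate (26 mol %), t-BuOOH (2 equiv, decane), 4 Å MS, CH2Cl2, −20 °C
Reagents that add atoms: tert-butyl hydroperoxide, CC(C)(C)OO
Why: Katsuki–Sharpless asymmetric epoxidation of a primary allylic alcohol, in which the titanium tartrate should deliver oxygen to the C7=C8 face chosen by the D-tartrate (the face of the lactone oxygen), setting C7 and C8 under reagent control and leaving the electron-poor exocyclic methylene untouched.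

Step 10
Reactants: 15; 16 3-methylbutanoic acid
Product: 17 (3aS,5R,6S,7R,8S,8aR)-5-[(tert-butyldimethylsilyl)oxy]-7-hydroxy-7-(hydroxymethyl)-6-methyl-3-methylidene-2-oxooctahydro-2H-cyclohepta[b]furan-8-yl 3-methylbutanoate
Conditions: Ti(OiPr)4 (1.5 equiv), CH2Cl2, rt
Reagents that add atoms: none
Why: Titanium-mediated opening of a 2,3-epoxy alcohol by a carboxylic acid (Sharpless C3-selective opening), in which the acid attacks C8 within the titanium chelate (C7 is quaternary) with inversion, so the ester ends on the face opposite the lactone oxygen and the C7 hydroxyl keeps its configuration.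

Step 11
Reactants: 17
Product: 18 (3aS,5R,6S,7S,8S,8aR)-5-[(tert-butyldimethylsilyl)oxy]-7-formyl-7-hydroxy-6-methyl-3-methylidene-2-oxooctahydro-2H-cyclohepta[b]furan-8-yl 3-methylbutanoate
Conditions: Dess–Martin periodinane, NaHCO3, CH2Cl2, 0 °C
Reagents that add atoms: none
Why: Dess–Martin oxidation converts the primary alcohol into the aldehyde while the tertiary hydroxyl is inert and the quaternary C7 cannot epimerise or eliminate.

Step 12
Reactants: 18; 19 (1Z)-1-bromoprop-1-ene
Product: 20 (3aS,5R,6S,7R,8S,8aR)-5-[(tert-butyldimethylsilyl)oxy]-7-hydroxy-7-[(2Z)-1-hydroxybut-2-en-1-yl]-6-methyl-3-methylidene-2-oxooctahydro-2H-cyclohepta[b]furan-8-yl 3-methylbutanoate (both carbinol epimers)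
Conditions: CrCl2 (6 equiv), NiCl2 (2 mol %), DMSO, rt
Reagents that add atoms: none
Why: Nozaki–Hiyama–Kishi reaction, in which the alkenylchromium reagent should add only to the aldehyde with retention of the Z geometry while esters, lactone and methylene lactone are tolerated; the new carbinol centre is not controlled and is removed in step 13.

Step 13
Reactants: 20
Product: 21 (3aS,5R,6S,7S,8S,8aR)-7-[(2Z)-but-2-enoyl]-5-[(tert-butyldimethylsilyl)oxy]-7-hydroxy-6-methyl-3-methylidene-2-oxooctahydro-2H-cyclohepta[b]furan-8-yl 3-methylbutanoate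
Conditions: Dess–Martin periodinane, NaHCO3, CH2Cl2, 0 °C
Reagents that add atoms: none
Why: Buffered Dess–Martin oxidation of the secondary allylic alcohol should give the Z enone without Z to E isomerisation and converges both carbinol epimers.

Step 14
Reactants: 21
Product: 22 (3aS,5R,6S,7S,8S,8aR)-7-[(2Z)-but-2-enoyl]-5,7-dihydroxy-6-methyl-3-methylidene-2-oxooctahydro-2H-cyclohepta[b]furan-8-yl 3-methylbutanoate (CNP0186412.2)
Conditions: HF·pyridine, pyridine, THF, 0 °C to rt
Reagents that add atoms: none
Why: Fluoride-mediated desilylation under buffered, weakly acidic conditions frees the C5 hydroxyl without retro-aldol cleavage, acyl migration or isomerisation of the Z enone.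

**Compound list**
1 | (4S)-4-benzyl-3-propanoyl-1,3-oxazolidin-2-one | CCC(=O)N1C(=O)OC[C@@H]1Cc1ccccc1 | starting material
2 | pent-4-enal | C=CCCC=O | starting material
3 | (4S)-4-benzyl-3-[(2S,3R)-3-hydroxy-2-methylhept-6-enoyl]-1,3-oxazolidin-2-one | C=CCC[C@@H](O)[C@H](C)C(=O)N1C(=O)OC[C@@H]1Cc1ccccc1 | intermediate
4 | (2S,3R)-3-hydroxy-N-methoxy-N,2-dimethylhept-6-enamide | C=CCC[C@@H](O)[C@H](C)C(=O)N(C)OC | intermediate
5 | (2S,3R)-3-[(tert-butyldimethylsilyl)oxy]-N-methoxy-N,2-dimethylhept-6-enamide | C=CCC[C@@H](O[Si](C)(C)C(C)(C)C)[C@H](C)C(=O)N(C)OC | intermediate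
6 | vinylmagnesium bromide | C=C[Mg]Br | starting material
7 | (4S,5R)-5-[(tert-butyldimethylsilyl)oxy]-4-methylnona-1,8-dien-3-one | C=CCC[C@@H](O[Si](C)(C)C(C)(C)C)[C@H](C)C(=O)C=C | intermediate
8 | (6R,7S)-6-[(tert-butyldimethylsilyl)oxy]-7-methylcyclohept-2-en-1-one | C1C[C@@H](O[Si](C)(C)C(C)(C)C)[C@H](C)C(=O)C=C1 | intermediate
9 | (6R,7S)-6-[(tert-butyldimethylsilyl)oxy]-7-methylcyclohepta-1,3-dien-1-yl trifluoromethanesulfonate | C1[C@@H](O[Si](C)(C)C(C)(C)C)[C@H](C)C(OS(=O)(=O)C(F)(F)F)=CC=C1 | intermediate
10 | (tributylstannyl)methanol | CCCC[Sn](CCCC)(CCCC)CO | starting material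
11 | [(6R,7R)-6-[(tert-butyldimethylsilyl)oxy]-7-methylcyclohepta-1,3-dien-1-yl]methanol | C1[C@@H](O[Si](C)(C)C(C)(C)C)[C@H](C)C(CO)=CC=C1 | intermediate
12 | 2-bromoprop-2-enoic acid | C=C(Br)C(=O)O | starting material
13 | allylpalladium carboxylate: six-membered C,O-palladacycle of divalent palladium, drawn as the η1 form of the π-allyl complex with other ligands omitted | C=C1C(=O)O[Pd][C@@H]2[C@H]1C[C@@H](O[Si](C)(C)C(C)(C)C)[C@H](C)C(CO)=C2 | intermediate
14 | (3aS,5R,6R,8aS)-5-[(tert-butyldimethylsilyl)oxy]-7-(hydroxymethyl)-6-methyl-3-methylidene-3,3a,4,5,6,8a-hexahydro-2H-cyclohepta[b]furan-2-one | C=C1C(=O)O[C@@H]2[C@H]1C[C@@H](O[Si](C)(C)C(C)(C)C)[C@H](C)C(CO)=C2 | intermediate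
15 | (3aS,5R,6S,7R,8R,8aR)-5-[(tert-butyldimethylsilyl)oxy]-7,8-epoxy-7-(hydroxymethyl)-6-methyl-3-methylideneoctahydro-2H-cyclohepta[b]furan-2-one | C=C1C(=O)O[C@@H]2[C@H]1C[C@@H](O[Si](C)(C)C(C)(C)C)[C@H](C)[C@]3(CO)O[C@H]23 | intermediate
16 | 3-methylbutanoic acid | CC(C)CC(=O)O | starting material
17 | (3aS,5R,6S,7R,8S,8aR)-5-[(tert-butyldimethylsilyl)oxy]-7-hydroxy-7-(hydroxymethyl)-6-methyl-3-methylidene-2-oxooctahydro-2H-cyclohepta[b]furan-8-yl 3-methylbutanoate | C=C1C(=O)O[C@@H]2[C@H]1C[C@@H](O[Si](C)(C)C(C)(C)C)[C@H](C)[C@@](O)(CO)[C@H]2OC(=O)CC(C)C | intermediate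
18 | (3aS,5R,6S,7S,8S,8aR)-5-[(tert-butyldimethylsilyl)oxy]-7-formyl-7-hydroxy-6-methyl-3-methylidene-2-oxooctahydro-2H-cyclohepta[b]furan-8-yl 3-methylbutanoate | C=C1C(=O)O[C@@H]2[C@H]1C[C@@H](O[Si](C)(C)C(C)(C)C)[C@H](C)[C@@](O)(C=O)[C@H]2OC(=O)CC(C)C | intermediate
19 | (1Z)-1-bromoprop-1-ene | C/C=C\Br | starting material
20 | (3aS,5R,6S,7R,8S,8aR)-5-[(tert-butyldimethylsilyl)oxy]-7-hydroxy-7-[(2Z)-1-hydroxybut-2-en-1-yl]-6-methyl-3-methylidene-2-oxooctahydro-2H-cyclohepta[b]furan-8-yl 3-methylbutanoate (carbinol epimers) | C=C1C(=O)O[C@@H]2[C@H]1C[C@@H](O[Si](C)(C)C(C)(C)C)[C@H](C)[C@@](O)(C(O)/C=C\C)[C@H]2OC(=O)CC(C)C | intermediate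
21 | (3aS,5R,6S,7S,8S,8aR)-7-[(2Z)-but-2-enoyl]-5-[(tert-butyldimethylsilyl)oxy]-7-hydroxy-6-methyl-3-methylidene-2-oxooctahydro-2H-cyclohepta[b]furan-8-yl 3-methylbutanoate | C=C1C(=O)O[C@@H]2[C@H]1C[C@@H](O[Si](C)(C)C(C)(C)C)[C@H](C)[C@@](O)(C(=O)/C=C\C)[C@H]2OC(=O)CC(C)C | intermediate
22 | (3aS,5R,6S,7S,8S,8aR)-7-[(2Z)-but-2-enoyl]-5,7-dihydroxy-6-methyl-3-methylidene-2-oxooctahydro-2H-cyclohepta[b]furan-8-yl 3-methylbutanoate | C=C1C(=O)O[C@@H]2[C@H]1C[C@@H](O)[C@H](C)[C@@](O)(C(=O)/C=C\C)[C@H]2OC(=O)CC(C)C | target

**Step count and risks**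
Total step count: 14. Longest linear sequence: 14 steps (from 1 and 2).

Steps most likely to fail:

Step 8 (proposed new method). What may go wrong: β-hydride elimination from the allylpalladium before C–O closure, oligomerisation of the bromoacrylate or of the product by further carbopalladation, oxidation of the primary alcohol by the organopalladium halide, or carbopalladation on the wrong diene face. The fallback uses known chemistry, sets out from 11 and returns at 14. The same two bonds are made by the manganese triacetate oxidative lactone annulation of a conjugated diene. Compound 11 is heated with Mn(OAc)3·2H2O and KOAc in AcOH/Ac2O at 70 °C: the carboxymethyl radical adds to C4, the allyl radical is oxidised and closed by the carboxyl group at C3, and the primary alcohol is acetylated under the conditions, which should give the cis-fused lactone acetate F1. K2CO3 in MeOH removes the acetate to give the hydroxy lactone F2. Its dianion (LDA, THF, −78 °C) is aminomethylated with dimethylmethyleneiminium iodide to the Mannich base F3; MeI converts this into the methiodide F4, and NaHCO3 eliminates trimethylamine to return 14.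

Step 9. What may go wrong: slow or poorly face-selective epoxidation, because the tartrate has to deliver oxygen to the face that carries the lactone oxygen and the C6 methyl (mismatched double stereodifferentiation). The fallback sets out from 14 and returns at 18; it takes the opposite epoxide and moves the inversion from C8 to C7. Compound 14 is epoxidised with the enantiomeric catalyst (Ti(OiPr)4, L-(+)-diisopropyl tartrate, t-BuOOH, 4 Å MS, CH2Cl2, −20 °C), expected to be the matched case, to give the 7,8-epoxide on the face opposite the lactone oxygen F5. Acid-catalysed hydrolysis (cat. HClO4, THF/H2O, 0 °C) opens it at the tertiary carbon C7 with inversion to the triol F6. Oxoammonium oxidation selective for the primary alcohol (TEMPO, N-chlorosuccinimide, Bu4NCl, pH 8.6 buffer/CH2Cl2) gives the dihydroxy aldehyde F7, and acylation of its only secondary hydroxyl (3-methylbutanoic anhydride, DMAP, CH2Cl2, 0 °C) gives 18.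

Step 10. What may go wrong: attack at the tertiary C7 instead of C8, no reaction at the hindered C8 (it sits next to the lactone C–O), or migration of the new acyl group to the primary hydroxyl. The fallback sets out from 15 and returns at 18; regiocontrol is handed to a carbonyl group instead of the titanium chelate. Compound 15 is oxidised (Dess–Martin periodinane, NaHCO3, CH2Cl2, 0 °C) to the epoxy aldehyde F8, whose quaternary α-carbon cannot be attacked, and 16 with Cs2CO3 (0.2 equiv) in DMF at 40 °C opens the epoxide at the β-carbon C8 with inversion to give 18 directly.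

Further compounds
F1 | step 8 | acetate of the 3-demethylidene analogue of 14 (cis-fused lactone, CH2 at C3, CH2OAc at C7) | C1C(=O)O[C@@H]2[C@H]1C[C@@H](O[Si](C)(C)C(C)(C)C)[C@H](C)C(COC(C)=O)=C2
F2 | step 8 | 3-demethylidene analogue of 14 (hydroxy lactone) | C1C(=O)O[C@@H]2[C@H]1C[C@@H](O[Si](C)(C)C(C)(C)C)[C@H](C)C(CO)=C2
F3 | step 8 | 3-[(dimethylamino)methyl] lactone (Mannich base, C3 epimers) | CN(C)CC1C(=O)O[C@@H]2[C@H]1C[C@@H](O[Si](C)(C)C(C)(C)C)[C@H](C)C(CO)=C2
F4 | step 8 | trimethylammonium iodide of F3 (methiodide) | C[N+](C)(C)CC1C(=O)O[C@@H]2[C@H]1C[C@@H](O[Si](C)(C)C(C)(C)C)[C@H](C)C(CO)=C2.[I-]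
F5 | step 9 | 7,8-epoxide of 14 on the face opposite the lactone oxygen (diastereomer of 15) | C=C1C(=O)O[C@@H]2[C@H]1C[C@@H](O[Si](C)(C)C(C)(C)C)[C@H](C)[C@@]3(CO)O[C@@H]23
F6 | step 9 | 7,8-dihydroxy-7-(hydroxymethyl) triol (8-deacyl 17) | C=C1C(=O)O[C@@H]2[C@H]1C[C@@H](O[Si](C)(C)C(C)(C)C)[C@H](C)[C@@](O)(CO)[C@H]2O
F7 | step 9 | 7-formyl-7,8-diol (8-deacyl 18) | C=C1C(=O)O[C@@H]2[C@H]1C[C@@H](O[Si](C)(C)C(C)(C)C)[C@H](C)[C@@](O)(C=O)[C@H]2O
F8 | step 10 | 7,8-epoxy-7-carbaldehyde (aldehyde of 15) | C=C1C(=O)O[C@@H]2[C@H]1C[C@@H](O[Si](C)(C)C(C)(C)C)[C@H](C)[C@]3(C=O)O[C@H]23
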